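The route rests on disconnecting the C4–C4a bond of the pyran ring (ring C) of this (2S,4R)-flavan-4-ol. The key step is an intramolecular Friedel–Crafts hydroxyalkylation that exploits the phloroglucinol-type ring A: C4a, the only free carbon ortho to O1, is activated by O1 and the C5 methoxy (ortho) and by the C7 methoxy (para) and attacks a Me2AlCl-bound aldehyde. One operation closes ring C, creates the C4 carbinol and sets the 2,4-trans relationship under control of C2 and the peri C5 methoxy. The precursor is the open-chain (S)-3-aryloxy-3-phenylpropanal, made by Mitsunobu inversion of a commercial (R)-β-hydroxy ester with 3,5-dimethoxy-2-prenylphenol and partial reduction.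

Key step: step 4

Remark: flavan numbering is used (O1, C2, C3, C4, C4a, C5 to C8, C8a; ring A is the benzo ring, ring C the pyran ring). (2S,4R) is the 2,4-trans arrangement, with the C2 phenyl and the C4 hydroxyl on opposite faces of ring C. Both enantiomers of ethyl 3-hydroxy-3-phenylpropanoate are assumed to be commercial.

Step 1
Reactants: 1 3,5-dimethoxyphenol; 2 prenyl bromide (1-bromo-3-methylbut-2-ene)
Product: 4 3,5-dimethoxy-2-(3-methylbut-2-en-1-yl)phenol, via sodium 3,5-dimethoxyphenoxide 3 (not isolated)
Conditions: NaH (1.0 equiv), toluene, 0 °C to rt; then 2 (1.0 equiv), rt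
Reagents that add atoms: none
Why: C-allylation of a sodium phenoxide contact ion pair in a non-polar solvent should go to the ortho carbon through a sodium-bridged SN2 transition state, followed by tautomerisation of the dienone; the two ortho carbons of 1 are equivalent by symmetry, so a single ortho-prenyl phenol is expected, with the O-prenyl ether and the para isomer as separable minor products.

Step 2
Reactants: 4 3,5-dimethoxy-2-(3-methylbut-2-en-1-yl)phenol; 5 ethyl (R)-3-hydroxy-3-phenylpropanoate
Product: 6 ethyl (S)-3-[3,5-dimethoxy-2-(3-methylbut-2-en-1-yl)phenoxy]-3-phenylpropanoate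
Conditions: PPh3, DIAD (slow addition), THF, 0 °C to rt
Reagents that add atoms: none
Why: In this Mitsunobu etherification the phenoxide of 4 should displace the benzylic oxyphosphonium group of 5 by SN2 with inversion, turning the (R)-carbinol into the (S)-aryl ether carbon that becomes C2, while slow addition at 0 °C holds back E1cB loss to ethyl cinnamate.

Step 3
Reactants: 6 ethyl (S)-3-[3,5-dimethoxy-2-(3-methylbut-2-en-1-yl)phenoxy]-3-phenylpropanoate
Product: 8 (S)-3-[3,5-dimethoxy-2-(3-methylbut-2-en-1-yl)phenoxy]-3-phenylpropanal, via diisobutylaluminium hemiacetal 7 (not isolated)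
Conditions: iBu2AlH (1.1 equiv), CH2Cl2, −78 °C; MeOH, then aq. potassium sodium tartrate
Reagents that add atoms: none
Why: Partial reduction of the ester by iBu2AlH should stop at the tetrahedral aluminium hemiacetal 7, which is held at −78 °C by chelation to the β-aryloxy oxygen and collapses to the aldehyde only on quench; C2 is untouched, and the crude aldehyde is used at once to avoid β-elimination of the phenol.

Step 4
Reactants: 8 (S)-3-[3,5-dimethoxy-2-(3-methylbut-2-en-1-yl)phenoxy]-3-phenylpropanal
Product: 10 (2S,4R)-5,7-dimethoxy-8-(3-methylbut-2-en-1-yl)-2-phenylchroman-4-ol, via chloro(methyl)aluminium alkoxide 9 (not isolated)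
Conditions: Me2AlCl (2 equiv), CH2Cl2 (0.01 M), −78 to −40 °C; then aq. potassium sodium tartrate, 0 °C
Reagents that add atoms: none
Why: Me2AlCl binds the aldehyde oxygen and the activated carbonyl carbon is attacked by C4a of ring A; the Wheland intermediate rearomatises by loss of the C4a proton, which is an intramolecular Friedel–Crafts hydroxyalkylation (arene–aldehyde cyclisation of the Prins family). Ring C closes in a 6-exo-trig mode with respect to the C=O group through a chair-like transition state. The new C4 stereocentre is controlled by C2 and by the C5 methoxy: the phenyl group sits equatorial at C2 and the aluminium-bound oxygen should take the pseudo-axial position to escape peri (A(1,3)) strain with the C5 methoxy, which places O4 trans to the phenyl group, that is 4R. The step needs regioselectivity, secured because C4a is the only free carbon ortho to O1 and the only one the three-atom tether can reach. It also needs chemoselectivity over a carbonyl-ene reaction of the prenyl group, secured because that reaction would have to close an 8- or 9-membered ring. Me2AlCl is chosen because its Al–CH3 bond consumes the liberated proton as methane and leaves the product as the neutral alkoxide 9, so the electron-rich benzylic C4–O bond should not ionise and neither the prenyl group nor the C2 ether meets Brønsted acid.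

Compound list
1 | 3,5-dimethoxyphenol | COc1cc(O)cc(OC)c1 | starting material
2 | prenyl bromide (1-bromo-3-methylbut-2-ene) | CC(C)=CCBr | starting material
3 | sodium 3,5-dimethoxyphenoxide | COc1cc([O-])cc(OC)c1.[Na+] | intermediate (not isolated)
4 | 3,5-dimethoxy-2-(3-methylbut-2-en-1-yl)phenol | COc1cc(OC)c(CC=C(C)C)c(O)c1 | intermediate
5 | ethyl (R)-3-hydroxy-3-phenylpropanoate | CCOC(=O)C[C@@H](O)c1ccccc1 | starting material
6 | ethyl (S)-3-[3,5-dimethoxy-2-(3-methylbut-2-en-1-yl)phenoxy]-3-phenylpropanoate | CCOC(=O)C[C@H](Oc1cc(OC)cc(OC)c1CC=C(C)C)c1ccccc1 | intermediate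
7 | diisobutylaluminium hemiacetal of 6 (mixture at the hemiacetal carbon) | CCOC(O[Al](CC(C)C)CC(C)C)C[C@H](Oc1cc(OC)cc(OC)c1CC=C(C)C)c1ccccc1 | intermediate (not isolated)
8 | (S)-3-[3,5-dimethoxy-2-(3-methylbut-2-en-1-yl)phenoxy]-3-phenylpropanal | O=CC[C@H](Oc1cc(OC)cc(OC)c1CC=C(C)C)c1ccccc1 | intermediate
9 | chloro(methyl)aluminium alkoxide of the target, (2S,4R) | COc1cc(OC)c2c(c1CC=C(C)C)O[C@H](c1ccccc1)C[C@H]2O[Al](C)Cl | intermediate (not isolated)
10 | (2S,4R)-5,7-dimethoxy-8-(3-methylbut-2-en-1-yl)-2-phenylchroman-4-ol (2,4-trans-5,7-dimethoxy-8-prenylflavan-4-ol) | COc1cc(OC)c2c(c1CC=C(C)C)O[C@H](c1ccccc1)C[C@H]2O | target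

Total step count: 4. Longest linear sequence: 4 steps (1 → 4 → 6 → 8 → 10).

Steps most likely to fail

Step 4 (key step). What may go wrong: ionisation of the electron-rich benzylic C4–O bond of the product, leading to elimination or oligomerisation; retro-oxa-Michael loss of phenol 4 from the Lewis-acid-bound aldehyde; or incomplete facial selectivity at C4. The fallback sets out from 6 and comes back to the route at 10, and keeps the same C4–C4a ring closure at the ketone oxidation level. Saponification of 6 (LiOH, THF/H2O, 0 °C) should give (S)-3-[3,5-dimethoxy-2-(3-methylbut-2-en-1-yl)phenoxy]-3-phenylpropanoic acid F1. Intramolecular Friedel–Crafts acylation of C4a through the mixed anhydride (trifluoroacetic anhydride, CH2Cl2, 0 °C) should then close ring C to (2S)-5,7-dimethoxy-8-(3-methylbut-2-en-1-yl)flavanone F2. Reduction with NaBH4 (MeOH, 0 °C) is expected to deliver hydride axially and give the 2,4-cis alcohol (2S,4S)-5,7-dimethoxy-8-(3-methylbut-2-en-1-yl)flavan-4-ol F3. Mitsunobu inversion at C4 with 4-nitrobenzoic acid (PPh3, DIAD, THF) should give (2S,4R)-5,7-dimethoxy-8-(3-methylbut-2-en-1-yl)flavan-4-yl 4-nitrobenzoate F4, and methanolysis (K2CO3, MeOH, rt) should release 10.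

Step 2. What may go wrong: E1cB elimination of the activated β-hydroxy ester to ethyl cinnamate, and partial loss of configuration through an SN1 pathway at the benzylic carbon, both favoured by the slow attack of the ortho-substituted phenol. The fallback sets out from 4 and comes back at 8, and makes the C2–O bond by asymmetric catalysis instead of inversion. Iridium-catalysed enantioselective allylic etherification of 4 with cinnamyl methyl carbonate ([Ir(cod)Cl]2, a chiral phosphoramidite ligand in the enantiomer that delivers the S ether, K3PO4, THF, rt) should give the branched ether (S)-1,5-dimethoxy-2-(3-methylbut-2-en-1-yl)-3-[(1-phenylprop-2-en-1-yl)oxy]benzene F5. Hydroboration of the terminal vinyl group with 9-BBN (THF, 0 °C; then NaOH, H2O2), which should leave the trisubstituted prenyl alkene alone, should give (S)-3-[3,5-dimethoxy-2-(3-methylbut-2-en-1-yl)phenoxy]-3-phenylpropan-1-ol F6. Oxidation with Dess–Martin periodinane (CH2Cl2, NaHCO3, 0 °C) should then give 8.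

Step 1. What may go wrong: competing O-alkylation, attack at the para carbon between the two methoxy groups, and double prenylation. The fallback sets out from 1 and comes back at 4, and brings the prenyl group in through oxygen. O-Alkylation of 1 with tert-butyl 2-methylbut-3-en-2-yl carbonate under catalysis by zerovalent palladium (Pd(PPh3)4, THF, 0 °C) should give the tertiary allyl ether 1,3-dimethoxy-5-[(2-methylbut-3-en-2-yl)oxy]benzene F7. Aromatic Claisen rearrangement of F7 (toluene, 110 °C) should move the allyl unit, with allylic transposition, to one of the two equivalent ortho carbons and give 4 after tautomerisation.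

Further compounds
F1 | step 4 | (S)-3-[3,5-dimethoxy-2-(3-methylbut-2-en-1-yl)phenoxy]-3-phenylpropanoic acid | OC(=O)C[C@H](Oc1cc(OC)cc(OC)c1CC=C(C)C)c1ccccc1
F2 | step 4 | (2S)-5,7-dimethoxy-8-(3-methylbut-2-en-1-yl)flavanone | COc1cc(OC)c2c(c1CC=C(C)C)O[C@H](c1ccccc1)CC2=O
F3 | step 4 | (2S,4S)-5,7-dimethoxy-8-(3-methylbut-2-en-1-yl)flavan-4-ol (2,4-cis) | COc1cc(OC)c2c(c1CC=C(C)C)O[C@H](c1ccccc1)C[C@@H]2O
F4 | step 4 | (2S,4R)-5,7-dimethoxy-8-(3-methylbut-2-en-1-yl)flavan-4-yl 4-nitrobenzoate | COc1cc(OC)c2c(c1CC=C(C)C)O[C@H](c1ccccc1)C[C@H]2OC(=O)c1ccc(cc1)[N+](=O)[O-]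
F5 | step 2 | (S)-1,5-dimethoxy-2-(3-methylbut-2-en-1-yl)-3-[(1-phenylprop-2-en-1-yl)oxy]benzene | C=C[C@H](Oc1cc(OC)cc(OC)c1CC=C(C)C)c1ccccc1
F6 | step 2 | (S)-3-[3,5-dimethoxy-2-(3-methylbut-2-en-1-yl)phenoxy]-3-phenylpropan-1-ol | OCC[C@H](Oc1cc(OC)cc(OC)c1CC=C(C)C)c1ccccc1
F7 | step 1 | 1,3-dimethoxy-5-[(2-methylbut-3-en-2-yl)oxy]benzene | COc1cc(OC)cc(OC(C)(C)C=C)c1
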